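Everything rests on removing, in one retrosynthetic stroke, the aromaticity of ring B and its three C–Br bonds. Ring B is a catechol (C3–OH, C4–OH) in which C2, C5 and C6 all carry bromine and C1 carries the only carbon substituent, which is exactly where exhaustive bromination of a 4-alkylcyclohexane-1,2-dione ends. In a single operation four equivalents of Br2 dehydrogenate the diketone ring and brominate C2, C5 and C6, while the electron-poor ring A keeps its C5–H. The precursor is racemic 3,4-diacetoxy-2,6-dibromobenzyl (3,4-dioxocyclohexyl)methyl ether, whose ether bond is forged earlier on an unhindered alicyclic primary alcohol.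

Key step: step 9

Remark: in both rings C1 is the carbon that bears the CH2O group; 3-cyclohexene-1-methanol is used as the racemate, the alicyclic ring B intermediates are carried as racemates or epimer mixtures because aromatisation erases their stereocentres, and the dione is drawn as the diketone although it should exist largely as its enols.

Step 1
Reactants: 1 isovanillin
Product: 3 2,6-dibromo-3-hydroxy-4-methoxybenzaldehyde, via 2-bromoisovanillin 2 (not isolated)
Conditions: Br2 (2.3 equiv), NaOAc (3 equiv), AcOH, rt → 45 °C
Reagents that add atoms: bromine, BrBr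
Why: Electrophilic aromatic bromination in which the free C3–OH, the strongest donor on the ring, directs first to its ortho carbon C2 and then to its para carbon C6, whereas C5 is activated only by the weaker methoxy group and should stay free.

Step 2
Reactants: 3 2,6-dibromo-3-hydroxy-4-methoxybenzaldehyde
Product: 4 2,6-dibromo-3,4-dihydroxybenzaldehyde
Conditions: BBr3 (2.5 equiv), CH2Cl2, −78 °C → rt; ice–water
Reagents that add atoms: none
Why: Lewis-acid aryl methyl ether cleavage, in which boron binds the methoxy oxygen (helped by the neighbouring phenol and the para formyl group) and bromide removes the methyl group by SN2, is placed here because no benzylic ether yet exists that BBr3 could destroy.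

Step 3
Reactants: 4 2,6-dibromo-3,4-dihydroxybenzaldehyde
Product: 5 3,4-diacetoxy-2,6-dibromobenzaldehyde
Conditions: Ac2O (2.6 equiv), pyridine (4 equiv), CH2Cl2, 0 °C → rt
Reagents that add atoms: acetic anhydride, CC(=O)OC(C)=O
Why: Base-mediated O-acetylation of both phenols (nucleophilic acyl substitution), run with pyridine rather than acid so that the aldehyde is not turned into its geminal diacetate, installs the ester groups that later deactivate ring A.

Step 4
Reactants: 5 3,4-diacetoxy-2,6-dibromobenzaldehyde
Product: 6 3,4-diacetoxy-2,6-dibromobenzyl alcohol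
Conditions: BH3·THF (1.0 equiv), THF, 0 °C; aq NH4Cl
Reagents that add atoms: none
Why: Chemoselective carbonyl reduction with neutral, electrophilic borane, which reduces aldehydes far faster than aryl esters and brings no alkoxide or borohydride base that could strip the activated aryl acetates.

Step 5
Reactants: 6 3,4-diacetoxy-2,6-dibromobenzyl alcohol
Product: 7 3,4-diacetoxy-2,6-dibromobenzyl bromide
Conditions: PBr3 (0.5 equiv), CH2Cl2, 0 °C → rt
Reagents that add atoms: phosphorus tribromide, BrP(Br)Br
Why: Bromodehydroxylation with PBr3, in which the alcohol becomes a phosphite leaving group that bromide displaces by SN2 at the primary benzylic carbon, suits this substrate because the acidic medium leaves aryl acetates alone and the electron-poor ring cannot alkylate itself.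

Step 6
Reactants: 7 3,4-diacetoxy-2,6-dibromobenzyl bromide; 8 3-cyclohexene-1-methanol (racemic)
Product: 9 3,4-diacetoxy-2,6-dibromobenzyl (cyclohex-3-en-1-yl)methyl ether (racemic)
Conditions: 8 (2 equiv), AgOTf (1.3 equiv), 2,6-di-tert-butylpyridine (1.5 equiv), 4 Å MS, CH2Cl2, 0 °C → rt, dark
Reagents that add atoms: none
Why: AgOTf-assisted Williamson-type etherification, in which the halophilic silver cation pulls bromide off the benzylic carbon as insoluble AgBr while the unhindered primary hydroxyl of 8 attacks in an SN2-like manner, and the non-nucleophilic pyridine base takes up the acid without touching the aryl acetates that an alkoxide would strip.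

Step 7
Reactants: 9 3,4-diacetoxy-2,6-dibromobenzyl (cyclohex-3-en-1-yl)methyl ether
Product: 10 3,4-diacetoxy-2,6-dibromobenzyl (cis-3,4-dihydroxycyclohexyl)methyl ether (racemic, both C1 epimers)
Conditions: OsO4 (2 mol %), NMO (1.3 equiv), citric acid (1 equiv), t-BuOH–acetone–H2O, rt; aq NaHSO3
Reagents that add atoms: OsO4, O=[Os](=O)(=O)=O (delivers both oxygens); NMO, C[N+]1([O-])CCOCC1, and water, O (restock them)
Why: Upjohn dihydroxylation, in which OsO4 adds to the only C=C by a concerted suprafacial [3+2] cycloaddition that sets the C3 and C4 carbinol centres cis to each other while either ring face may be attacked (the C1 epimers converge later), and the citric acid buffer neutralises the liberated N-methylmorpholine so that the aryl acetates are not hydrolysed.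

Step 8
Reactants: 10 3,4-diacetoxy-2,6-dibromobenzyl (cis-3,4-dihydroxycyclohexyl)methyl ether
Product: 11 3,4-diacetoxy-2,6-dibromobenzyl (3,4-dioxocyclohexyl)methyl ether (racemic)
Conditions: (COCl)2 (3 equiv), DMSO (6 equiv), CH2Cl2, −78 °C; Et3N (10 equiv), −78 → −10 °C; pH 5 buffer; used at once
Reagents that add atoms: none
Why: Double Swern oxidation, in which both secondary hydroxyls are converted into alkoxysulfonium ions before base is added so that the two carbonyls form together by ylide fragmentation without glycol C–C cleavage, removes the two carbinol stereocentres and exposes the aryl acetates only to cold, non-nucleophilic Et3N.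

Step 9
Reactants: 11 3,4-diacetoxy-2,6-dibromobenzyl (3,4-dioxocyclohexyl)methyl ether
Product: 14 3,4-diacetoxy-2,6-dibromobenzyl 2,5,6-tribromo-3,4-dihydroxybenzyl ether, via bromodione 12 (not isolated), via catechol ether 13 (not isolated)
Conditions: Br2 (4.0 equiv, slow addition), NaOAc (6 equiv), AcOH–CH2Cl2, 10 °C → rt → 40 °C, dark; aq Na2S2O4 wash
Reagents that add atoms: bromine, BrBr
Why: Dione 11 reacts through its enol tautomers: Br2 attacks an α-carbon (C5 is drawn, C2 serves equally) to give 12, acetate-assisted loss of HBr leaves a hydroxycyclohexadienone, and this non-aromatic phenol tautomer shifts a proton to become catechol 13. The freed C3–OH and C4–OH then steer three rapid electrophilic aromatic substitutions to C2 and C5 (ortho) and C6 (para), so one Br2 pays for the dehydrogenation and three make the new C–Br bonds; should bromination and HBr loss interleave differently, the end point and the bromine count stay the same. The closest known reaction type is the bromine-induced dehydrogenation of diosphenols, cyclic 1,2-diketones and cyclohexenones to brominated phenols, coupled with the exhaustive ring bromination of 4-alkylcatechols. No ring is closed and no stereocentre is made, and the single stereocentre C1 of 11 is erased. The selectivity required is ring B over the ring A C5–H, and it is secured by the two acetoxy and two bromo groups, which leave ring A far less nucleophilic than an enol or a free catechol. NaOAc absorbs the five equivalents of HBr so that the benzylic ether is not cleaved, exact stoichiometry and darkness hold back ipso attack at C1 and radical benzylic bromination, and the Na2S2O4 wash returns any o-quinone to the catechol.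

Step 10
Reactants: 14 3,4-diacetoxy-2,6-dibromobenzyl 2,5,6-tribromo-3,4-dihydroxybenzyl ether
Product: 15 2,6-dibromo-3,4-dihydroxybenzyl 2,5,6-tribromo-3,4-dihydroxybenzyl ether (target)
Conditions: N2H4·H2O (5 equiv), degassed THF, 0 °C, Ar; cold aq NaH2PO4/dilute HCl to pH 4
Reagents that add atoms: none
Why: Hydrazinolysis (aminolysis of activated aryl esters), in which the α-effect nucleophile removes both acetyl groups at 0 °C, the aprotic solvent denies the para-hydroxybenzylic ether an alcohol with which it could exchange by way of a quinone methide, and hydrazine together with argon keeps both catechols in the reduced state.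

Compound list
1 | isovanillin (3-hydroxy-4-methoxybenzaldehyde) | COc1ccc(C=O)cc1O | starting material
2 | 2-bromoisovanillin (2-bromo-3-hydroxy-4-methoxybenzaldehyde), not isolated | COc1ccc(C=O)c(Br)c1O | intermediate
3 | 2,6-dibromo-3-hydroxy-4-methoxybenzaldehyde | COc1cc(Br)c(C=O)c(Br)c1O | intermediate
4 | 2,6-dibromo-3,4-dihydroxybenzaldehyde | Oc1cc(Br)c(C=O)c(Br)c1O | intermediate
5 | 3,4-diacetoxy-2,6-dibromobenzaldehyde | CC(=O)Oc1cc(Br)c(C=O)c(Br)c1OC(C)=O | intermediate
6 | 3,4-diacetoxy-2,6-dibromobenzyl alcohol | CC(=O)Oc1cc(Br)c(CO)c(Br)c1OC(C)=O | intermediate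
7 | 3,4-diacetoxy-2,6-dibromobenzyl bromide | CC(=O)Oc1cc(Br)c(CBr)c(Br)c1OC(C)=O | intermediate
8 | 3-cyclohexene-1-methanol (racemic) | OCC1CCC=CC1 | starting material
9 | 3,4-diacetoxy-2,6-dibromobenzyl (cyclohex-3-en-1-yl)methyl ether (racemic) | CC(=O)Oc1cc(Br)c(COCC2CCC=CC2)c(Br)c1OC(C)=O | intermediate
10 | 3,4-diacetoxy-2,6-dibromobenzyl (cis-3,4-dihydroxycyclohexyl)methyl ether (racemic, one enantiomeric series drawn, C1 epimers unassigned) | CC(=O)Oc1cc(Br)c(COCC2CC[C@@H](O)[C@@H](O)C2)c(Br)c1OC(C)=O | intermediate
11 | 3,4-diacetoxy-2,6-dibromobenzyl (3,4-dioxocyclohexyl)methyl ether (racemic, key-step precursor) | CC(=O)Oc1cc(Br)c(COCC2CCC(=O)C(=O)C2)c(Br)c1OC(C)=O | intermediate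
12 | 3,4-diacetoxy-2,6-dibromobenzyl (5-bromo-3,4-dioxocyclohexyl)methyl ether (stereoisomer mixture), not isolated | CC(=O)Oc1cc(Br)c(COCC2CC(Br)C(=O)C(=O)C2)c(Br)c1OC(C)=O | intermediate
13 | 3,4-diacetoxy-2,6-dibromobenzyl 3,4-dihydroxybenzyl ether, not isolated | CC(=O)Oc1cc(Br)c(COCc2ccc(O)c(O)c2)c(Br)c1OC(C)=O | intermediate
14 | 3,4-diacetoxy-2,6-dibromobenzyl 2,5,6-tribromo-3,4-dihydroxybenzyl ether (ring A diacetate of the target) | CC(=O)Oc1cc(Br)c(COCc2c(Br)c(O)c(O)c(Br)c2Br)c(Br)c1OC(C)=O | intermediate
15 | 2,6-dibromo-3,4-dihydroxybenzyl 2,5,6-tribromo-3,4-dihydroxybenzyl ether (CNP0152798.0, achiral) | Oc1cc(Br)c(COCc2c(Br)c(O)c(O)c(Br)c2Br)c(Br)c1O | target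

Total step count: 10. Longest linear sequence: 10 steps (1 → 15); alcohol 8 is bought and enters at step 6.

Steps most likely to fail

Step 9. The sequence may stall at brominated but not yet aromatised dione stages. The newly para-hydroxybenzylic ether may undergo acetolysis or cleavage by HBr. Bromine may attack ipso at C1 or oxidise the catechol, which leaves ring B underbrominated. The fallback brings ring B in already aromatic; it sets out from bromide 7 and comes back at 14. Purchased 3,4-dihydroxybenzaldehyde is silylated (TBSCl, imidazole, DMF) to 3,4-bis(tert-butyldimethylsilyloxy)benzaldehyde F1. This is reduced (NaBH4, MeOH, 0 °C) to 3,4-bis(tert-butyldimethylsilyloxy)benzyl alcohol F2. Coupling with 7 (AgOTf, 2,6-di-tert-butylpyridine, CH2Cl2) gives 3,4-diacetoxy-2,6-dibromobenzyl 3,4-bis(tert-butyldimethylsilyloxy)benzyl ether F3. Et3N·3HF in THF at 0 °C should free catechol 13, now isolated, without touching the acetates. Ordinary exhaustive bromination (Br2, 3.0 equiv, NaOAc, AcOH, rt, dark) should then carry 13 to 14.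

Step 8. The second oxidation may lag behind the first. Excess activated DMSO may chlorinate or methylthiomethylate the enolised product, and the dione may condense with itself or oxidise in air during isolation. The fallback reaches the dione from a ketone instead of a diol; it sets out from bromide 7 and comes back at 11, bypassing 9 and 10. Bromide 7 is coupled (AgOTf, 2,6-di-tert-butylpyridine, CH2Cl2) with purchased 4-(hydroxymethyl)cyclohexanone to give 3,4-diacetoxy-2,6-dibromobenzyl (4-oxocyclohexyl)methyl ether F4. Its two α-methylene groups are equivalent, so a Riley oxidation (SeO2, dioxane with a little water, 70 °C) can lead only to 11.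

Step 6. Substitution may be sluggish at a benzylic carbon that is flanked by two bromines on an electron-poor ring. Adventitious water may hydrolyse the halide, and acetyl groups may be transferred to the excess alcohol. The fallback makes the C–O bond at the aldehyde oxidation level, on a flat and less hindered carbon; it sets out from aldehyde 5 and comes back at 9, bypassing 6 and 7. Alcohol 8 is silylated (TMSCl, Et3N, CH2Cl2) to (cyclohex-3-en-1-ylmethoxy)trimethylsilane F5. Aldehyde 5 and F5 are then joined by reductive etherification (Et3SiH, 3 equiv, TMSOTf, 10 mol %, CH2Cl2, −78 °C). The excess silane and the low temperature serve to reduce the oxocarbenium ion before it can close onto the ring alkene.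

Further compounds
F1 | step 9 | 3,4-bis(tert-butyldimethylsilyloxy)benzaldehyde | CC(C)(C)[Si](C)(C)Oc1ccc(C=O)cc1O[Si](C)(C)C(C)(C)C
F2 | step 9 | 3,4-bis(tert-butyldimethylsilyloxy)benzyl alcohol | CC(C)(C)[Si](C)(C)Oc1ccc(CO)cc1O[Si](C)(C)C(C)(C)C
F3 | step 9 | 3,4-diacetoxy-2,6-dibromobenzyl 3,4-bis(tert-butyldimethylsilyloxy)benzyl ether | CC(=O)Oc1cc(Br)c(COCc2ccc(O[Si](C)(C)C(C)(C)C)c(O[Si](C)(C)C(C)(C)C)c2)c(Br)c1OC(C)=O
F4 | step 8 | 3,4-diacetoxy-2,6-dibromobenzyl (4-oxocyclohexyl)methyl ether | CC(=O)Oc1cc(Br)c(COCC2CCC(=O)CC2)c(Br)c1OC(C)=O
F5 | step 6 | (cyclohex-3-en-1-ylmethoxy)trimethylsilane (racemic) | C[Si](C)(C)OCC1CCC=CC1
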